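Ring B (the bromophenol ring: OH on C1, diaryl-ether oxygen on C2, Br on C5) is not joined to ring A by an aryl–oxygen coupling but grown on an oxygen that ring A already carries. One base-mediated Michael–Claisen annulation of the ring-A aryloxyacetone with methyl acrylate forms the C2–C3 and C5–C6 bonds and closes ring B as a 4-aryloxycyclohexane-1,3-dione. It exploits the O,O,Br pattern on C2, C1 and C5: the carbonyl beside the ether carbon becomes the C1 hydroxyl, the remote carbonyl becomes C5–Br. The precursor is 1-(3,5-dibromo-2-methoxyphenoxy)propan-2-one, made by O-alkylation of a phenol; deoxybromination and dehydrogenation finish the arene.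

Key step: step 4

Remark 1: the target has no stereocentre, so there is no enantiomer to select; the one stereocentre that appears on the way (the aryloxy-bearing ring carbon of 8–11) is racemic and vanishes on aromatization.
Remark 2: only charge-neutral covalent intermediates are numbered; ion pairs that exist in passing within one operation (enolates, the peracid adduct, the enol oxyphosphonium bromide) are treated as mechanism in the Why lines.

Step 1
Reactants: 1 3,5-dibromo-2-hydroxybenzaldehyde
Product: 2 3,5-dibromo-2-methoxybenzaldehyde
Conditions: MeI (1.5 equiv), K2CO3 (1.5 equiv), DMF, rt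
Reagents that add atoms: iodomethane, CI
Why: Williamson O-methylation of the acidic dibromophenoxide; the non-enolizable aldehyde and the aryl bromides are inert to carbonate.

Step 2
Reactants: 2 3,5-dibromo-2-methoxybenzaldehyde
Product: 4 3,5-dibromo-2-methoxyphenol, via aryl formate 3 (not isolated)
Conditions: mCPBA (1.3 equiv), CH2Cl2, 0 °C → rt; aq NaHCO3 wash; then K2CO3 (cat.), MeOH, rt
Reagents that add atoms: 3-chloroperoxybenzoic acid (mCPBA), OOC(=O)c1cccc(Cl)c1
Why: Baeyer–Villiger (Dakin-type) oxidation in which the ortho-methoxy group favours aryl over hydride migration, followed by base-catalysed methanolysis of the labile aryl formate.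

Step 3
Reactants: 4 3,5-dibromo-2-methoxyphenol; 5 chloroacetone
Product: 6 1-(3,5-dibromo-2-methoxyphenoxy)propan-2-one
Conditions: K2CO3 (1.5 equiv), KI (cat.), acetone, reflux
Reagents that add atoms: none
Why: Williamson ether synthesis by SN2 attack of the phenoxide on the activated α-chloroketone (iodide catalysis of Finkelstein type), which sets the diaryl-ether oxygen of the target at an sp3 carbon.

Step 4
Reactants: 6 1-(3,5-dibromo-2-methoxyphenoxy)propan-2-one; 7 methyl acrylate
Product: 9 4-(3,5-dibromo-2-methoxyphenoxy)cyclohexane-1,3-dione (racemic), via Michael adduct 8 (not isolated)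
Conditions: t-BuOK (2.2 equiv), THF, −10 °C; 7 (1.05 equiv) added slowly; → rt; then 1 M HCl
Reagents that add atoms: none
Why: Under equilibrating tert-butoxide the enolate at the aryloxy-bearing CH2 of 6, the more acidic α-position because of the inductive pull of oxygen, adds to the β-carbon of 7 to give keto ester 8; after proton transfer the methyl-ketone enolate attacks the ester carbonyl and expels methoxide. The closest known reaction type is the consecutive Michael–Claisen annulation of substituted acetones with acrylates to 4-substituted cyclohexane-1,3-diones. The carbocycle closes in a 6-(enolendo)-exo-trig Claisen (Dieckmann-type) mode. The one new stereocentre, the aryloxy-bearing C4, forms without control as a racemate and is erased on aromatization, so no controlling element is needed. The selectivity required is C–C bond formation at OCH2 and not at CH3, and a single addition of acrylate: the first rests on the acidity difference of the two α-positions, the second on slow addition of 7 and on the fast ring closure, which is pulled forward by deprotonation of the acidic dione (hence more than 2 equiv of base).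

Step 5
Reactants: 9 4-(3,5-dibromo-2-methoxyphenoxy)cyclohexane-1,3-dione
Product: 10 3-bromo-6-(3,5-dibromo-2-methoxyphenoxy)cyclohex-2-en-1-one (racemic)
Conditions: Ph3PBr2 (1.1 equiv), Et3N (1.1 equiv), CH2Cl2, 0 °C → rt
Reagents that add atoms: dibromotriphenylphosphorane, BrP(Br)(c1ccccc1)(c1ccccc1)c1ccccc1
Why: Deoxybromination of a cyclic 1,3-dione with a triphenylphosphine dihalide (O-phosphonylation of the enolate, then addition–elimination by bromide with loss of Ph3PO) is a standard route to β-bromo enones, and the enolate oxygen remote from the aryloxy-bearing carbon is both less hindered and less deactivated inductively, so bromine should end on that carbon.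

Step 6
Reactants: 10 3-bromo-6-(3,5-dibromo-2-methoxyphenoxy)cyclohex-2-en-1-one
Product: 13 5-bromo-2-(3,5-dibromo-2-methoxyphenoxy)phenol, via alpha-bromo ketone 11 (not isolated), via dienone tautomer 12 (not isolated)
Conditions: LiHMDS (1.1 equiv), THF, −78 °C; NBS (1.0 equiv), −78 °C; DBU (1.5 equiv), −78 °C → rt; then 1 M HCl
Reagents that add atoms: none
Why: α-Halogenation/dehydrohalogenation aromatization of a cyclohexenone: LiHMDS removes the α′-proton at C6 (kinetically preferred in enones and further acidified by the aryloxy group), NBS brominates the enolate at carbon to give 11, DBU eliminates HBr towards C5 to give the cross-conjugated dienone 12, and 12 tautomerizes irreversibly to the phenol, the single equivalent of NBS being consumed before any phenol exists.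

Compound list
1 | 3,5-dibromo-2-hydroxybenzaldehyde (3,5-dibromosalicylaldehyde) | O=Cc1cc(Br)cc(Br)c1O | starting material
2 | 3,5-dibromo-2-methoxybenzaldehyde | COc1c(Br)cc(Br)cc1C=O | intermediate
3 | 3,5-dibromo-2-methoxyphenyl formate | COc1c(Br)cc(Br)cc1OC=O | intermediate
4 | 3,5-dibromo-2-methoxyphenol | COc1c(Br)cc(Br)cc1O | intermediate
5 | chloroacetone (1-chloropropan-2-one) | CC(=O)CCl | starting material
6 | 1-(3,5-dibromo-2-methoxyphenoxy)propan-2-one | CC(=O)COc1cc(Br)cc(Br)c1OC | intermediate
7 | methyl acrylate | C=CC(=O)OC | starting material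
8 | methyl 4-(3,5-dibromo-2-methoxyphenoxy)-5-oxohexanoate (racemic) | COC(=O)CCC(Oc1cc(Br)cc(Br)c1OC)C(C)=O | intermediate
9 | 4-(3,5-dibromo-2-methoxyphenoxy)cyclohexane-1,3-dione (racemic) | COc1c(Br)cc(Br)cc1OC1CCC(=O)CC1=O | intermediate
10 | 3-bromo-6-(3,5-dibromo-2-methoxyphenoxy)cyclohex-2-en-1-one (racemic) | COc1c(Br)cc(Br)cc1OC1CCC(Br)=CC1=O | intermediate
11 | 3,6-dibromo-6-(3,5-dibromo-2-methoxyphenoxy)cyclohex-2-en-1-one (racemic) | COc1c(Br)cc(Br)cc1OC1(Br)CCC(Br)=CC1=O | intermediate
12 | 3-bromo-6-(3,5-dibromo-2-methoxyphenoxy)cyclohexa-2,5-dien-1-one (keto tautomer of 13, CH2 at C4) | COc1c(Br)cc(Br)cc1OC1=CCC(Br)=CC1=O | intermediate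
13 | 5-bromo-2-(3,5-dibromo-2-methoxyphenoxy)phenol (achiral) | COc1c(Br)cc(Br)cc1Oc1ccc(Br)cc1O | target

Total step count: 6
Longest linear sequence: 6 steps (1 → 13; the route is fully linear)

Steps most likely to fail

Step 4. The acrylate may be taken up at the methyl carbon, a second acrylate may add at the aryloxy carbon before ring closure, or the acrylate may oligomerize under alkoxide. The fallback sets out from 4 and comes back at 8. Phenol 4 would be O-alkylated with commercial methyl 2-chloroacetoacetate (K2CO3, acetone, reflux) to methyl 2-(3,5-dibromo-2-methoxyphenoxy)-3-oxobutanoate F1. Its only acidic C–H lies between two carbonyls, so a Michael addition to 7 under catalytic base (DBU cat., MeCN, rt) can occur only there and only once. This would give dimethyl 2-acetyl-2-(3,5-dibromo-2-methoxyphenoxy)pentanedioate F2. Krapcho demethoxycarbonylation of the β-keto ester (LiCl, wet DMSO, 130 °C) would then deliver keto ester 8, now isolated. Compound 8 would be closed to 9 with t-BuOK by the Claisen half of step 4 alone.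

Step 5. Phosphorus may be transferred to the enol oxygen beside the aryloxy-bearing carbon, which would place bromine on the wrong ring carbon (poor regioselectivity between the two oxygens). The fallback sets out from 9 and comes back at 13; it replaces kinetic O-activation by a reversible condensation and carries the remote carbon as C–N. Dione 9 would be condensed with ammonium acetate (toluene, AcOH cat., reflux, water removal). Under these equilibrating conditions nitrogen should settle on the carbonyl carbon away from the electron-withdrawing aryloxy group, giving 3-amino-6-(3,5-dibromo-2-methoxyphenoxy)cyclohex-2-en-1-one F3. NBS (CH2Cl2, 0 °C) would brominate the nucleophilic C2 to 3-amino-2-bromo-6-(3,5-dibromo-2-methoxyphenoxy)cyclohex-2-en-1-one F4. DBU (MeCN, 60 °C) would induce loss of HBr and tautomerization to 5-amino-2-(3,5-dibromo-2-methoxyphenoxy)phenol F5. Diazotization (NaNO2, aq HBr, 0 °C) to 4-(3,5-dibromo-2-methoxyphenoxy)-3-hydroxybenzenediazonium bromide F6 and Sandmeyer bromination (CuBr, aq HBr, 60 °C) would give 13.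

Step 6. Bromine may be transferred to a position other than C6 (C2 or C4 of the enone, or the ring of the phenoxide once it is freed), or the elimination may stall. The fallback sets out from 10 and comes back at 12; it replaces halogenation/base elimination by a selenoxide syn-elimination. The lithium enolate of 10 (LiHMDS, THF, −78 °C) would be trapped with PhSeCl to give 3-bromo-6-(3,5-dibromo-2-methoxyphenoxy)-6-(phenylselanyl)cyclohex-2-en-1-one F7. Oxidation (H2O2, pyridine, CH2Cl2, 0 °C) would give 3-bromo-6-(3,5-dibromo-2-methoxyphenoxy)-6-(phenylseleninyl)cyclohex-2-en-1-one F8. Its syn-elimination can only take a hydrogen from C5 and so should deliver dienone 12, which tautomerizes to 13.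

Further compounds
F1 | step 4 | methyl 2-(3,5-dibromo-2-methoxyphenoxy)-3-oxobutanoate (racemic) | COC(=O)C(Oc1cc(Br)cc(Br)c1OC)C(C)=O
F2 | step 4 | dimethyl 2-acetyl-2-(3,5-dibromo-2-methoxyphenoxy)pentanedioate (racemic) | COC(=O)CCC(Oc1cc(Br)cc(Br)c1OC)(C(C)=O)C(=O)OC
F3 | step 5 | 3-amino-6-(3,5-dibromo-2-methoxyphenoxy)cyclohex-2-en-1-one (racemic) | COc1c(Br)cc(Br)cc1OC1CCC(N)=CC1=O
F4 | step 5 | 3-amino-2-bromo-6-(3,5-dibromo-2-methoxyphenoxy)cyclohex-2-en-1-one (racemic) | COc1c(Br)cc(Br)cc1OC1CCC(N)=C(Br)C1=O
F5 | step 5 | 5-amino-2-(3,5-dibromo-2-methoxyphenoxy)phenol | COc1c(Br)cc(Br)cc1Oc1ccc(N)cc1O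
F6 | step 5 | 4-(3,5-dibromo-2-methoxyphenoxy)-3-hydroxybenzenediazonium bromide | COc1c(Br)cc(Br)cc1Oc1ccc([N+]#N)cc1O.[Br-]
F7 | step 6 | 3-bromo-6-(3,5-dibromo-2-methoxyphenoxy)-6-(phenylselanyl)cyclohex-2-en-1-one (racemic) | COc1c(Br)cc(Br)cc1OC1([Se]c2ccccc2)CCC(Br)=CC1=O
F8 | step 6 | 3-bromo-6-(3,5-dibromo-2-methoxyphenoxy)-6-(phenylseleninyl)cyclohex-2-en-1-one (mixture of diastereomers) | COc1c(Br)cc(Br)cc1OC1([Se](=O)c2ccccc2)CCC(Br)=CC1=O
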